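Retrosynthesis cuts the 3'-O galloyl ester, then the aryl ether bond O1–C8a of ring C, then C2–C1' (ring B to the chain), and last C4–C4a (chain to ring A).
The enabling feature: O1 is bonded both to C8a of ring A and to the benzylic C2, so it can arrive as a C2 carbinol of fixed configuration and be joined to a ring A that carries bromine at C8a and only the O5/O7 resorcinol oxygens.
Forward: 5-bromoresorcinol dibenzyl ether is iodinated ortho to bromine and its Grignard reagent opens methyl (S)-glycidate (C4–C4a); O3 is benzylated; the Weinreb amide takes up the ring B Grignard reagent (C2–C1'); the ketone is reduced; palladium-catalysed etherification closes ring C, the only ring formed; MOM removal, galloylation and one hydrogenolysis finish.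
Stereochemistry: C3 (S) comes from methyl (S)-glycidate; C2 (R) from hydride delivery to a zinc chelate (1,2-anti); the ring closure breaks no bond at either centre, so anti becomes 2,3-trans (2R,3S).
O3' of ring B is singled out from the start: it is created from an aldehyde carbon by Baeyer–Villiger oxidation and carried as a MOM ether beside benzyl ethers.

Key step: step 11

Remark: flavan numbering (O1, C2, C3, C4, C4a, C5 to C8, C8a; ring B primed) is used for all intermediates, open-chain ones included; 9 and 19 are taken as catalogue compounds.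

Step 1
Reactants: 1 5-bromoresorcinol
Product: 2 1,3-bis(benzyloxy)-5-bromobenzene
Conditions: BnBr, K2CO3, DMF, 60 °C
Reagents that add atoms: benzyl bromide, BrCc1ccccc1
Why: Williamson etherification of both phenoxides should go to completion and installs the benzyl ethers that stay until the last step.

Step 2
Reactants: 2 1,3-bis(benzyloxy)-5-bromobenzene
Product: 3 1,5-bis(benzyloxy)-3-bromo-2-iodobenzene
Conditions: NIS, TFA (cat.), MeCN, 0 °C → rt
Reagents that add atoms: N-iodosuccinimide, O=C1CCC(=O)N1I
Why: Electrophilic aromatic iodination should occur ortho to bromine, a position para to one benzyloxy group and ortho to the other and less crowded than the one between the two ethers, so that the future C4a is flanked by bromine (C8a) and oxygen (C5).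

Step 3
Reactants: 3 1,5-bis(benzyloxy)-3-bromo-2-iodobenzene; 4 methyl (S)-glycidate
Product: 6 methyl (2S)-3-[2,4-bis(benzyloxy)-6-bromophenyl]-2-hydroxypropanoate, via aryl Grignard reagent 5 (not isolated)
Conditions: iPrMgCl·LiCl, THF, −40 °C; then CuI (10 mol%), 4, −40 → −20 °C; NH4Cl (aq.)
Reagents that add atoms: none
Why: Iodine–magnesium exchange is far faster than bromine–magnesium exchange, and the copper-catalysed SN2 opening of the glycidic ester at its unsubstituted carbon (cuprate epoxide opening) forms C4–C4a without touching the stereocentre, which becomes C3 (S).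

Step 4
Reactants: 6 methyl (2S)-3-[2,4-bis(benzyloxy)-6-bromophenyl]-2-hydroxypropanoate
Product: 7 methyl (2S)-2-(benzyloxy)-3-[2,4-bis(benzyloxy)-6-bromophenyl]propanoate
Conditions: BnBr, Ag2O, 4 Å molecular sieves, CH2Cl2, rt, dark
Reagents that add atoms: benzyl bromide, BrCc1ccccc1
Why: Silver-oxide-promoted Williamson benzylation needs no strong base, so the α-hydroxy ester should be etherified without epimerisation, and the O3 benzyl ether later serves both as the chelating group and as the block on O3 in the ring closure.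

Step 5
Reactants: 7 methyl (2S)-2-(benzyloxy)-3-[2,4-bis(benzyloxy)-6-bromophenyl]propanoate
Product: 8 (2S)-2-(benzyloxy)-3-[2,4-bis(benzyloxy)-6-bromophenyl]-N-methoxy-N-methylpropanamide
Conditions: MeNH(OMe)·HCl, iPrMgCl, THF, −20 °C
Reagents that add atoms: N,O-dimethylhydroxylamine hydrochloride, CNOC.Cl
Why: Aminolysis of the methyl ester by the chloromagnesium amide (Weinreb amide formation) is fast at −20 °C, where iPrMgCl should neither exchange with the electron-rich aryl bromide nor enolise the α-alkoxy ester.

Step 6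
Reactants: 9 5-bromo-2,3-dihydroxybenzaldehyde
Product: 10 2,3-bis(benzyloxy)-5-bromobenzaldehyde
Conditions: BnBr, K2CO3, DMF, 60 °C
Reagents that add atoms: benzyl bromide, BrCc1ccccc1
Why: Williamson etherification caps both phenols, leaving the aldehyde carbon to mark the position of the one oxygen that must later differ from the other two.

Step 7
Reactants: 10 2,3-bis(benzyloxy)-5-bromobenzaldehyde
Product: 12 2,3-bis(benzyloxy)-5-bromophenol, via aryl formate 11 (not isolated)
Conditions: mCPBA, CH2Cl2, rt; then K2CO3 (cat.), MeOH, rt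
Reagents that add atoms: meta-chloroperoxybenzoic acid, OOC(=O)c1cccc(Cl)c1
Why: In the Baeyer–Villiger (Dakin-type) oxidation the electron-rich 2-alkoxyaryl group migrates in preference to hydrogen, and methanolysis of the formate should give the single free phenol that becomes O3'.

Step 8
Reactants: 12 2,3-bis(benzyloxy)-5-bromophenol
Product: 13 1,2-bis(benzyloxy)-5-bromo-3-(methoxymethoxy)benzene
Conditions: NaH, MOMCl, THF/DMF, 0 °C → rt
Reagents that add atoms: chloromethyl methyl ether, COCCl
Why: Williamson-type alkylation of the sodium phenoxide gives a MOM acetal that tolerates Grignard formation, hydride and carbonate base and can later be removed by acid in the presence of benzyl ethers.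

Step 9
Reactants: 13 1,2-bis(benzyloxy)-5-bromo-3-(methoxymethoxy)benzene; 8 (2S)-2-(benzyloxy)-3-[2,4-bis(benzyloxy)-6-bromophenyl]-N-methoxy-N-methylpropanamide
Product: 15 (2S)-2-(benzyloxy)-1-[3,4-bis(benzyloxy)-5-(methoxymethoxy)phenyl]-3-[2,4-bis(benzyloxy)-6-bromophenyl]propan-1-one, via ring B Grignard reagent 14 (not isolated)
Conditions: 13, Mg turnings, I2 (cat.), THF, 50 °C; decanted solution added to 8, THF, 0 °C → rt; NH4Cl (aq.)
Reagents that add atoms: none
Why: In this Weinreb ketone synthesis the magnesium-chelated tetrahedral adduct prevents a second addition and the ring A bromide is inert to an aryl Grignard reagent, so C2–C1' should form without epimerising C3.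

Step 10
Reactants: 15 (2S)-2-(benzyloxy)-1-[3,4-bis(benzyloxy)-5-(methoxymethoxy)phenyl]-3-[2,4-bis(benzyloxy)-6-bromophenyl]propan-1-one
Product: 16 (1R,2S)-2-(benzyloxy)-1-[3,4-bis(benzyloxy)-5-(methoxymethoxy)phenyl]-3-[2,4-bis(benzyloxy)-6-bromophenyl]propan-1-ol
Conditions: Zn(BH4)2, Et2O/CH2Cl2, −30 → 0 °C
Reagents that add atoms: none
Why: In this chelation-controlled reduction (Cram chelate model) zinc bridges the carbonyl oxygen and the O3 benzyl ether, and hydride should add to the face of the five-membered chelate opposite the arylmethyl group, which sets C2 as R, anti to O3.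

Step 11
Reactants: 16 (1R,2S)-2-(benzyloxy)-1-[3,4-bis(benzyloxy)-5-(methoxymethoxy)phenyl]-3-[2,4-bis(benzyloxy)-6-bromophenyl]propan-1-ol
Product: 17 (2R,3S)-3,5,7-tris(benzyloxy)-2-[3,4-bis(benzyloxy)-5-(methoxymethoxy)phenyl]chromane
Conditions: Pd(OAc)2 (5 mol%), 2-(di-tert-butylphosphino)-1,1'-binaphthyl (6 mol%), Cs2CO3, toluene, 70 °C
Reagents that add atoms: none
Why: Zerovalent palladium, formed in the flask from Pd(OAc)2 and the phosphine, inserts into the C8a–Br bond; carbonate-assisted exchange of bromide for the C2 alkoxide on divalent palladium gives a seven-membered aryl(alkoxo)palladacycle, and C–O reductive elimination forms O1–C8a and returns zerovalent palladium. The closest known reaction type is the intramolecular Buchwald–Hartwig etherification of secondary alcohols with aryl bromides to chromans and 2-arylchromans. Ring C closes as a six-membered ring by attack of the tethered oxygen on the ring A carbon (6-exo with respect to the C2–C3–C4–C4a tether, realised as heteroatom–aryl reductive elimination). No stereocentre is created: no bond to C2 or C3 is broken, so the anti (1R,2S) alcohol maps with retention onto the 2,3-trans (2R,3S) flavan, and the benzylic carbon is never made electrophilic. The step needs chemoselectivity for the C2 oxygen, secured because O3 is a benzyl ether and no other hydroxyl is free, and it needs reductive elimination to beat β-hydride elimination from the benzylic alkoxide, which the bulky electron-rich di-tert-butyl(biaryl)phosphine and the mild carbonate base should ensure.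

Step 12
Reactants: 17 (2R,3S)-3,5,7-tris(benzyloxy)-2-[3,4-bis(benzyloxy)-5-(methoxymethoxy)phenyl]chromane
Product: 18 2,3-bis(benzyloxy)-5-[(2R,3S)-3,5,7-tris(benzyloxy)chroman-2-yl]phenol
Conditions: HCl (2 M in MeOH), THF, 40 °C
Reagents that add atoms: none
Why: Acid-catalysed methanolysis of the aryl MOM acetal should free only O3', since benzyl ethers are inert to dilute acid and the alkyl aryl ether C2–O1 is not ionised under such mild conditions.

Step 13
Reactants: 18 2,3-bis(benzyloxy)-5-[(2R,3S)-3,5,7-tris(benzyloxy)chroman-2-yl]phenol; 19 3,4,5-tris(benzyloxy)benzoic acid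
Product: 20 2,3-bis(benzyloxy)-5-[(2R,3S)-3,5,7-tris(benzyloxy)chroman-2-yl]phenyl 3,4,5-tris(benzyloxy)benzoate
Conditions: DCC, DMAP (cat.), CH2Cl2, rt
Reagents that add atoms: none
Why: Steglich esterification acylates the only free hydroxyl of 18, the O3' phenol, so the galloyl group can go to no other oxygen.

Step 14
Reactants: 20 2,3-bis(benzyloxy)-5-[(2R,3S)-3,5,7-tris(benzyloxy)chroman-2-yl]phenyl 3,4,5-tris(benzyloxy)benzoate
Product: 21 gallocatechin 3'-O-gallate
Conditions: H2 (1 atm), Pd(OH)2 on carbon, THF/MeOH, rt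
Reagents that add atoms: none
Why: Catalytic hydrogenolysis should cleave all eight benzyl ethers (seven aryl, one alkyl) under neutral conditions that leave the aryl ester in place and neither epimerise C2 nor move the galloyl group to O4'.

Compound list
1 | 5-bromoresorcinol (5-bromobenzene-1,3-diol) | Oc1cc(O)cc(Br)c1 | starting material
2 | 1,3-bis(benzyloxy)-5-bromobenzene | Brc1cc(OCc2ccccc2)cc(OCc2ccccc2)c1 | intermediate
3 | 1,5-bis(benzyloxy)-3-bromo-2-iodobenzene | Brc1cc(OCc2ccccc2)cc(OCc2ccccc2)c1I | intermediate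
4 | methyl (S)-glycidate (methyl (2S)-oxirane-2-carboxylate) | COC(=O)[C@@H]1CO1 | starting material
5 | [2,4-bis(benzyloxy)-6-bromophenyl]magnesium chloride, LiCl complex, not isolated | Cl[Mg]c1c(Br)cc(OCc2ccccc2)cc1OCc1ccccc1 | intermediate
6 | methyl (2S)-3-[2,4-bis(benzyloxy)-6-bromophenyl]-2-hydroxypropanoate | COC(=O)[C@@H](O)Cc1c(Br)cc(OCc2ccccc2)cc1OCc1ccccc1 | intermediate
7 | methyl (2S)-2-(benzyloxy)-3-[2,4-bis(benzyloxy)-6-bromophenyl]propanoate | COC(=O)[C@@H](OCc1ccccc1)Cc1c(Br)cc(OCc2ccccc2)cc1OCc1ccccc1 | intermediate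
8 | (2S)-2-(benzyloxy)-3-[2,4-bis(benzyloxy)-6-bromophenyl]-N-methoxy-N-methylpropanamide | CON(C)C(=O)[C@@H](OCc1ccccc1)Cc1c(Br)cc(OCc2ccccc2)cc1OCc1ccccc1 | intermediate
9 | 5-bromo-2,3-dihydroxybenzaldehyde | O=Cc1cc(Br)cc(O)c1O | starting material
10 | 2,3-bis(benzyloxy)-5-bromobenzaldehyde | O=Cc1cc(Br)cc(OCc2ccccc2)c1OCc1ccccc1 | intermediate
11 | 2,3-bis(benzyloxy)-5-bromophenyl formate, not isolated | O=COc1cc(Br)cc(OCc2ccccc2)c1OCc1ccccc1 | intermediate
12 | 2,3-bis(benzyloxy)-5-bromophenol | Oc1cc(Br)cc(OCc2ccccc2)c1OCc1ccccc1 | intermediate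
13 | 1,2-bis(benzyloxy)-5-bromo-3-(methoxymethoxy)benzene | COCOc1cc(Br)cc(OCc2ccccc2)c1OCc1ccccc1 | intermediate
14 | [3,4-bis(benzyloxy)-5-(methoxymethoxy)phenyl]magnesium bromide, not isolated | COCOc1cc([Mg]Br)cc(OCc2ccccc2)c1OCc1ccccc1 | intermediate
15 | (2S)-2-(benzyloxy)-1-[3,4-bis(benzyloxy)-5-(methoxymethoxy)phenyl]-3-[2,4-bis(benzyloxy)-6-bromophenyl]propan-1-one | COCOc1cc(C(=O)[C@@H](OCc2ccccc2)Cc2c(Br)cc(OCc3ccccc3)cc2OCc2ccccc2)cc(OCc2ccccc2)c1OCc1ccccc1 | intermediate
16 | (1R,2S)-2-(benzyloxy)-1-[3,4-bis(benzyloxy)-5-(methoxymethoxy)phenyl]-3-[2,4-bis(benzyloxy)-6-bromophenyl]propan-1-ol | COCOc1cc([C@@H](O)[C@@H](OCc2ccccc2)Cc2c(Br)cc(OCc3ccccc3)cc2OCc2ccccc2)cc(OCc2ccccc2)c1OCc1ccccc1 | intermediate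
17 | (2R,3S)-3,5,7-tris(benzyloxy)-2-[3,4-bis(benzyloxy)-5-(methoxymethoxy)phenyl]chromane | COCOc1cc([C@H]2Oc3cc(OCc4ccccc4)cc(OCc4ccccc4)c3C[C@@H]2OCc2ccccc2)cc(OCc2ccccc2)c1OCc1ccccc1 | intermediate
18 | 2,3-bis(benzyloxy)-5-[(2R,3S)-3,5,7-tris(benzyloxy)chroman-2-yl]phenol | Oc1cc([C@H]2Oc3cc(OCc4ccccc4)cc(OCc4ccccc4)c3C[C@@H]2OCc2ccccc2)cc(OCc2ccccc2)c1OCc1ccccc1 | intermediate
19 | 3,4,5-tris(benzyloxy)benzoic acid | OC(=O)c1cc(OCc2ccccc2)c(OCc2ccccc2)c(OCc2ccccc2)c1 | starting material
20 | 2,3-bis(benzyloxy)-5-[(2R,3S)-3,5,7-tris(benzyloxy)chroman-2-yl]phenyl 3,4,5-tris(benzyloxy)benzoate | O=C(Oc1cc([C@H]2Oc3cc(OCc4ccccc4)cc(OCc4ccccc4)c3C[C@@H]2OCc2ccccc2)cc(OCc2ccccc2)c1OCc1ccccc1)c1cc(OCc2ccccc2)c(OCc2ccccc2)c(OCc2ccccc2)c1 | intermediate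
21 | gallocatechin 3'-O-gallate, 2,3-dihydroxy-5-[(2R,3S)-3,5,7-trihydroxychroman-2-yl]phenyl 3,4,5-trihydroxybenzoate | O=C(Oc1cc([C@H]2Oc3cc(O)cc(O)c3C[C@@H]2O)cc(O)c1O)c1cc(O)c(O)c(O)c1 | target

Total step count: 14.
Longest linear sequence: 11 steps from 5-bromoresorcinol (steps 1 to 5, then 9 to 14); the ring B branch (steps 6 to 8) joins at step 9.

Steps most likely to fail

1. Step 11. β-Hydride elimination from the palladium alkoxide, which oxidises the benzylic carbinol and removes bromine from ring A, may outrun C–O reductive elimination. The fallback sets out from 16 and returns at 17, and it changes the roles of the partners: ring A becomes the nucleophile in an oxidative coupling. Miyaura borylation (Pd(dppf)Cl2, bis(pinacolato)diboron, KOAc, dioxane, 80 °C; acetate is too weak a base to form the palladium alkoxide) would give the C8a pinacol boronate of 16, F1. Intramolecular Chan–Lam etherification (Cu(OAc)2, pyridine, 4 Å molecular sieves, air, CH2Cl2, rt) would then join O1 to C8a at divalent copper. No bond at C2 is broken, so the configuration should again be retained in 17.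

2. Step 3. The aryl metal has two ortho substituents, so opening of the epoxide may be slow. Loss of magnesium halide toward an aryne, attack on the ester carbonyl or coupling with 2-iodopropane could then take over. The fallback sets out from 2 and returns at 8, with ring A as the electrophile and a chiral glycolate enolate as the nucleophile.
Vilsmeier–Haack formylation (POCl3, DMF, 80 °C), directed ortho to bromine as in step 2, would give 2,4-bis(benzyloxy)-6-bromobenzaldehyde F2. Reduction (NaBH4, MeOH/THF, 0 °C) would give [2,4-bis(benzyloxy)-6-bromophenyl]methanol F3. PBr3 (Et2O, 0 °C) would give the benzylic bromide 1,5-bis(benzyloxy)-3-bromo-2-(bromomethyl)benzene F4, to be used crude because electron-rich benzylic bromides are labile.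
The auxiliary (4R)-4-benzyl-3-[(benzyloxy)acetyl]-1,3-oxazolidin-2-one F5 would be made from (R)-4-benzyloxazolidin-2-one (nBuLi, then benzyloxyacetyl chloride, THF, −78 °C). Evans asymmetric alkylation of its sodium enolate (NaN(SiMe3)2, THF, −78 → −45 °C) with F4 should occur on the face of the chelated Z-enolate away from the auxiliary benzyl group and give the (2S)-alkylated imide F6. Transamination (AlMe3, MeNH(OMe)·HCl, CH2Cl2, 0 °C → rt) would then deliver Weinreb amide 8.

3. Step 10. Facial selectivity may be poor if the zinc chelate forms incompletely and an open Felkin–Anh pathway toward the syn alcohol competes. The fallback sets out from 15 and returns at 16, replacing substrate control by reagent control: Corey–Bakshi–Shibata reduction with the (R)-configured 2-methyl-CBS-oxazaborolidine (catalytic) and BH3·SMe2 in toluene at −20 °C. With ring B as the larger flanking group this should deliver hydride to the same face as the zinc chelate. No new compound is made.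

Further compounds
F1 | step 11 | (1R,2S)-2-(benzyloxy)-1-[3,4-bis(benzyloxy)-5-(methoxymethoxy)phenyl]-3-[2,4-bis(benzyloxy)-6-(4,4,5,5-tetramethyl-1,3,2-dioxaborolan-2-yl)phenyl]propan-1-ol | COCOc1cc([C@@H](O)[C@@H](OCc2ccccc2)Cc2c(B3OC(C)(C)C(C)(C)O3)cc(OCc3ccccc3)cc2OCc2ccccc2)cc(OCc2ccccc2)c1OCc1ccccc1
F2 | step 3 | 2,4-bis(benzyloxy)-6-bromobenzaldehyde | O=Cc1c(Br)cc(OCc2ccccc2)cc1OCc1ccccc1
F3 | step 3 | [2,4-bis(benzyloxy)-6-bromophenyl]methanol | OCc1c(Br)cc(OCc2ccccc2)cc1OCc1ccccc1
F4 | step 3 | 1,5-bis(benzyloxy)-3-bromo-2-(bromomethyl)benzene | BrCc1c(Br)cc(OCc2ccccc2)cc1OCc1ccccc1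
F5 | step 3 | (4R)-4-benzyl-3-[(benzyloxy)acetyl]-1,3-oxazolidin-2-one | O=C1OC[C@@H](Cc2ccccc2)N1C(=O)COCc1ccccc1
F6 | step 3 | (4R)-4-benzyl-3-{(2S)-2-(benzyloxy)-3-[2,4-bis(benzyloxy)-6-bromophenyl]propanoyl}-1,3-oxazolidin-2-one | O=C1OC[C@@H](Cc2ccccc2)N1C(=O)[C@@H](OCc1ccccc1)Cc1c(Br)cc(OCc2ccccc2)cc1OCc1ccccc1
F0 | step 10 | none | none
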